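**Plan**

1. Locants follow tetrahydroquinolin-4(1H)-one numbering: ring A (pyridone) = N1, C2, C3, C4, C4a, C8a; ring B (carbocycle) = C4a, C5, C6, C7, C8, C8a.
2. Enabling feature: C8a of ring A is an enamine carbon, i.e. a masked ketone. Read as C=O, it makes C8 an α-methyl carbon, puts C7 in an aldol relation to it and C5 β to C7, with the C4 carbonyl as second activator on C4a, so ring B is a Robinson-type retron.
3. Retrosynthesis: N1 ⇒ O (4-pyranone 14); pyranone C–O bonds ⇒ 1,3,5-triketone 12; C2–C3 and C4–C4a ⇒ two enolate acylations; C7–C8 (aldol condensation) and C4a–C5 (Michael) ⇒ tert-butyl acetoacetate + (E)-undec-2-enal.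
4. Forward: ring B is made first in one flask (step 1), ring A is grown on it as a 4-pyranone (steps 2–4), hydrogenation removes C7=C8 and the benzyl group (step 5), and O is exchanged for N–OMe last (step 6).
5. Stereochemistry: C5 (R) is set in step 1 by the chiral secondary-amine catalyst; afterwards it carries no acidic hydrogen and no step touches it.
6. Helpers: the tert-butyl ester fixes the Michael site and is lost in step 1; the C7=C8 double bond left by the aldol condensation blocks C8, so steps 2 and 3 enolise only towards C4a and C3, and it is removed in step 5.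

Key step: step 1

Remark: the enolisable carbon next to the octyl-bearing centre in 3, 4, 5, 9 and 12 (the future C4a) is drawn without configuration; it becomes sp2 in step 4.

**Step 1**
Reactants: 1 tert-butyl 3-oxobutanoate; 2 (E)-undec-2-enal
Product: 6 (5R)-5-octylcyclohex-2-en-1-one, via Michael adduct 3 (not isolated), via cyclohexenone tert-butyl ester 4 (not isolated), via keto acid 5 (not isolated)
Conditions: (S)-2-{bis[3,5-bis(trifluoromethyl)phenyl](trimethylsilyloxy)methyl}pyrrolidine (10 mol%), toluene, rt; then TsOH·H2O (20 mol%), 80 °C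
Reagents that add atoms: none
Why: The amine condenses with 2 to an (E)-iminium ion, one face of which is covered by the diaryl(silyloxy)methyl group, so the central carbon of 1 (future C4a) should add to the open face of the β-carbon (future C5) and set C5 as R under catalyst control (organocatalytic Michael addition; by the usual shielding model the (S)-catalyst gives the 5R series). After hydrolysis to aldehyde 3, TsOH enolises the methyl ketone and its methyl carbon (future C8) attacks the aldehyde carbon (future C7) in an intramolecular aldol condensation, a 6-(enolendo)-exo-trig closure that forms the C7–C8 bond of ring B as the enone C=C of 4. Acidolysis of the tert-butyl ester (loss of isobutene) and decarboxylation of keto acid 5 then remove the activating group. The closest known reaction type is the amine-catalysed Michael/aldol condensation/decarboxylation of tert-butyl acetoacetate with enals to 5-substituted cyclohex-2-enones, an asymmetric Robinson-type annulation. The selectivity needed is secured by the substrate: the ester makes the central carbon the Michael donor, only the methyl group can close a six-membered ring (the central carbon would give a cyclobutane), and C5 bears no acidic hydrogen and cannot epimerise.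

**Step 2**
Reactants: 6 (5R)-5-octylcyclohex-2-en-1-one; 7 N,2-dimethoxy-N-methylacetamide
Product: 9 (5R)-6-(2-methoxyacetyl)-5-octylcyclohex-2-en-1-one, via lithium dienolate 8 (not isolated)
Conditions: LiN(iPr)2 (1.1 equiv), THF, −78 °C; then 7, −78 to 0 °C; 1 M HCl
Reagents that add atoms: none
Why: Kinetic deprotonation of the cyclohex-2-enone can occur only at the α'-carbon (future C4a) because the other α-carbon is the sp2 C8, and the lithium enolate adds to the chelating N-methoxy-N-methylamide to give a stable tetrahedral adduct that releases the β-diketone on work-up (enolate C-acylation, Claisen type), leaving C5 untouched.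

**Step 3**
Reactants: 9 (5R)-6-(2-methoxyacetyl)-5-octylcyclohex-2-en-1-one; 10 2-(benzyloxy)-N-methoxy-N-methylacetamide
Product: 12 1-(benzyloxy)-3-methoxy-4-[(6R)-6-octyl-2-oxocyclohex-3-en-1-yl]butane-2,4-dione, via dilithium dianion 11 (not isolated)
Conditions: LiN(iPr)2 (2.5 equiv), THF, −78 to −20 °C; then 10, −78 to 0 °C; 1 M HCl
Reagents that add atoms: none
Why: After the diketonate forms, the second equivalent of base should remove a proton from the exocyclic OMe-bearing carbon (future C3; Li–OMe chelation assists, C8 is sp2), and this more reactive terminus of the 1,3-dianion is acylated by the N-methoxy-N-methylamide to give the 1,3,5-triketone (β-diketone dianion acylation).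

**Step 4**
Reactants: 12 1-(benzyloxy)-3-methoxy-4-[(6R)-6-octyl-2-oxocyclohex-3-en-1-yl]butane-2,4-dione
Product: 13 (5R)-2-[(benzyloxy)methyl]-3-methoxy-5-octyl-5,6-dihydro-4H-chromen-4-one
Conditions: TsOH·H2O (10 mol%), toluene, 80 °C
Reagents that add atoms: none
Why: Acid-catalysed cyclodehydration of a 1,3,5-triketone (the enol oxygen on C8a adds to the terminal ketone C2, then water is lost) can give only the 4-pyranone with the central carbonyl as C4; the benzyl ether and C5 are not affected.

**Step 5**
Reactants: 13 (5R)-2-[(benzyloxy)methyl]-3-methoxy-5-octyl-5,6-dihydro-4H-chromen-4-one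
Product: 14 (5R)-2-(hydroxymethyl)-3-methoxy-5-octyl-5,6,7,8-tetrahydro-4H-chromen-4-one
Conditions: H2 (1 atm), 10% Pd/C, EtOAc–EtOH, rt
Reagents that add atoms: none
Why: Catalytic hydrogenation saturates the conjugated cis-disubstituted C7=C8 bond and cleaves the benzyl ether by hydrogenolysis, while the fully substituted 4-pyranone ring should be inert at 1 atm and C5 is not involved.

**Step 6**
Reactants: 14 (5R)-2-(hydroxymethyl)-3-methoxy-5-octyl-5,6,7,8-tetrahydro-4H-chromen-4-one
Product: 15 (5R)-2-(hydroxymethyl)-1,3-dimethoxy-5-octyl-5,6,7,8-tetrahydroquinolin-4(1H)-one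
Conditions: MeONH2·HCl (5 equiv), NaOAc (5 equiv), aq. EtOH, 80 °C, sealed tube
Reagents that add atoms: O-methylhydroxylamine hydrochloride, CON.Cl
Why: Methoxyamine adds to C2 or C8a of the 4-pyranone, the ring opens and recloses through nitrogen with loss of water (the classical 4-pyranone to 4-pyridone exchange known for amines and hydroxylamine), which should give the N-methoxy-4-pyridone without touching C5 or the primary alcohol.

**Compound list**

1 | tert-butyl 3-oxobutanoate | CC(=O)CC(=O)OC(C)(C)C | starting material
2 | (E)-undec-2-enal | CCCCCCCC/C=C/C=O | starting material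
3 | tert-butyl (3R)-2-acetyl-3-(2-oxoethyl)undecanoate (Michael adduct) | CCCCCCCC[C@H](CC=O)C(C(C)=O)C(=O)OC(C)(C)C | intermediate
4 | tert-butyl (6R)-6-octyl-2-oxocyclohex-3-ene-1-carboxylate | CCCCCCCC[C@@H]1CC=CC(=O)C1C(=O)OC(C)(C)C | intermediate
5 | (6R)-6-octyl-2-oxocyclohex-3-ene-1-carboxylic acid | CCCCCCCC[C@@H]1CC=CC(=O)C1C(=O)O | intermediate
6 | (5R)-5-octylcyclohex-2-en-1-one | CCCCCCCC[C@@H]1CC=CC(=O)C1 | intermediate
7 | N,2-dimethoxy-N-methylacetamide | COCC(=O)N(C)OC | starting material
8 | lithium (6R)-6-octylcyclohexa-1,3-dien-2-olate (kinetic enolate of 6) | CCCCCCCC[C@@H]1CC=CC(O[Li])=C1 | intermediate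
9 | (5R)-6-(2-methoxyacetyl)-5-octylcyclohex-2-en-1-one | CCCCCCCC[C@@H]1CC=CC(=O)C1C(=O)COC | intermediate
10 | 2-(benzyloxy)-N-methoxy-N-methylacetamide | CON(C)C(=O)COCc1ccccc1 | starting material
11 | dilithium dianion of 9 (bis-enolate, deprotonated at the ring carbon between the carbonyls and at the OMe-bearing carbon) | CCCCCCCC[C@@H]1CC=CC(O[Li])=C1C(O[Li])=COC | intermediate
12 | 1-(benzyloxy)-3-methoxy-4-[(6R)-6-octyl-2-oxocyclohex-3-en-1-yl]butane-2,4-dione | CCCCCCCC[C@@H]1CC=CC(=O)C1C(=O)C(OC)C(=O)COCc1ccccc1 | intermediate
13 | (5R)-2-[(benzyloxy)methyl]-3-methoxy-5-octyl-5,6-dihydro-4H-chromen-4-one | CCCCCCCC[C@@H]1CC=Cc2oc(COCc3ccccc3)c(OC)c(=O)c12 | intermediate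
14 | (5R)-2-(hydroxymethyl)-3-methoxy-5-octyl-5,6,7,8-tetrahydro-4H-chromen-4-one | CCCCCCCC[C@@H]1CCCc2oc(CO)c(OC)c(=O)c12 | intermediate
15 | (5R)-2-(hydroxymethyl)-1,3-dimethoxy-5-octyl-5,6,7,8-tetrahydroquinolin-4(1H)-one | CCCCCCCC[C@@H]1CCCc2c1c(=O)c(OC)c(CO)n2OC | target

**Totals**

Total step count: 6. Longest linear sequence: 6 steps (from 1 and 2).

**Steps most likely to fail**

Step 3. What may go wrong: the second deprotonation may take place at the ring γ-position (future C6) instead of the exocyclic carbon, or the dianion may be quenched by proton transfer from the α-alkoxy amide, so that C3 is not acylated cleanly. The fallback sets out from 9 and comes back at 14. Claisen condensation of 9 with dimethyl oxalate (NaOMe, MeOH–THF, 0 °C to rt) is reversible and uses a non-enolisable electrophile, so the doubly stabilised C3-acylated enolate is the thermodynamic sink, as in the methoxyacetyl/oxalate route to 3-methoxy-4-pyranone-2-carboxylates. It should give methyl 3-methoxy-2,4-dioxo-4-[(6R)-6-octyl-2-oxocyclohex-3-en-1-yl]butanoate F1. TsOH in toluene closes this to methyl (5R)-3-methoxy-5-octyl-4-oxo-5,6-dihydro-4H-chromene-2-carboxylate F2. Hydrogenation over Pd/C gives methyl (5R)-3-methoxy-5-octyl-4-oxo-5,6,7,8-tetrahydro-4H-chromene-2-carboxylate F3. NaBH4 with CaCl2 in EtOH–THF at 0 °C reduces the activated 2-ester to alcohol 14.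

Step 6. What may go wrong: slow addition of the weakly basic alkoxyamine to the fully substituted pyranone, or failure of the ring-opened oxime ether to reclose through nitrogen. The fallback sets out from 14 and comes back at 15. The more nucleophilic hydroxylamine (NH2OH·HCl, NaOAc, aq. EtOH, 80 °C) should give (5R)-1-hydroxy-2-(hydroxymethyl)-3-methoxy-5-octyl-5,6,7,8-tetrahydroquinolin-4(1H)-one F4. Methylation of the acidic N–OH group (MeI, K2CO3, DMF, rt) then gives 15; the primary alcohol is not deprotonated under these conditions.

Step 2. What may go wrong: O-acylation or incomplete C-acylation of the cross-conjugated enolate, and Michael self-condensation of enolate with enone. The fallback sets out from 6 and comes back at 9. Aldol addition of the same kinetic lithium enolate (LiN(iPr)2, THF, −78 °C) to methoxyacetaldehyde should give (5R)-6-(1-hydroxy-2-methoxyethyl)-5-octylcyclohex-2-en-1-one F5. Dess–Martin oxidation (CH2Cl2, rt) of the secondary alcohol then gives diketone 9.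

**Further compounds**

F1 | step 3 | methyl 3-methoxy-2,4-dioxo-4-[(6R)-6-octyl-2-oxocyclohex-3-en-1-yl]butanoate | CCCCCCCC[C@@H]1CC=CC(=O)C1C(=O)C(OC)C(=O)C(=O)OC
F2 | step 3 | methyl (5R)-3-methoxy-5-octyl-4-oxo-5,6-dihydro-4H-chromene-2-carboxylate | CCCCCCCC[C@@H]1CC=Cc2oc(C(=O)OC)c(OC)c(=O)c12
F3 | step 3 | methyl (5R)-3-methoxy-5-octyl-4-oxo-5,6,7,8-tetrahydro-4H-chromene-2-carboxylate | CCCCCCCC[C@@H]1CCCc2oc(C(=O)OC)c(OC)c(=O)c12
F4 | step 6 | (5R)-1-hydroxy-2-(hydroxymethyl)-3-methoxy-5-octyl-5,6,7,8-tetrahydroquinolin-4(1H)-one | CCCCCCCC[C@@H]1CCCc2c1c(=O)c(OC)c(CO)n2O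
F5 | step 2 | (5R)-6-(1-hydroxy-2-methoxyethyl)-5-octylcyclohex-2-en-1-one | CCCCCCCC[C@@H]1CC=CC(=O)C1C(O)COC
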